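**Route in one sentence:** catalytic enantioselective 1,4-addition of arylboronic acid 12 to the C2=C3 bond of the fully substituted, achiral chromone 11 forms the C2–C1′ bond, attaches ring B and sets the only stereocentre.

## Structural features

The target is a flavanone: benzo ring A is fused to dihydropyranone ring C (O1, C2, C3, C4=O, C4a, C8a), and C2 carries the 4-hydroxyphenyl ring B. Ring A is hexasubstituted (C4a acyl, C5–OH, C6–CH3, C7–OH, C8–prenyl, C8a–O1), so it has no aromatic C–H and every substituent must be placed without ambiguity. C2 is the only stereocentre, (S) as read from the SMILES; it has no stereogenic neighbour, is benzylic, bears O1 and lies β to the C4 ketone, so it is erased by retro-oxa-Michael opening to the chalcone, most easily under base once the 5- and 4′-hydroxyls are free. The fragile groups are the prenyl alkene next to the 7-OH (acid closes it to a chroman; it is also lost on hydrogenation), the electron-rich phenols and the C2–O1 bond. The difficulty is twofold: the absolute configuration at C2, and the constitution of ring A, because the two oxygens ortho to C4a (O1 and O5) are not equivalent and a closure that cannot tell them apart also gives the 8-methyl-6-prenyl isomer. The key step exploits that C2 is the β-carbon of the C4 ketone and carries ring B: the C2–C1′ bond is that of a β-aryl ketone and can be made, together with the stereocentre, by face-selective 1,4-arylation of the C2=C3 bond of a flat, configurationally inert chromone. The route to that chromone exploits that ring A is a 2-methylphloroglucinol in which O1 is the oxygen para to the C6 methyl, on the local mirror axis through C6 and C8a; a precursor with only that oxygen free has two equivalent ortho carbons (the future C8 and C4a), and the constitutional problem disappears.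

## Logic of the disconnections

**14 ⇒ 13.** The three O–CH2OCH3 bonds at O5, O7 and O4′ are cut. The phenols must be masked through organometallic, basic and oxidative steps, and acetals are the one group that leaves without base (which would open ring C), hydrogen (prenyl) or strong Lewis acid. The forward step must be acidic enough to cleave three aryl acetals and mild enough to spare the prenyl/7-OH pair and C2.

**13 ⇒ 11 + 12 (key).** The C2–C1′ bond is cut. This removes ring B and the only stereocentre in one stroke and leaves 11, which is achiral, planar and unable to ring-open or racemise, plus the purchasable 12. The forward step must deliver the aryl group to the Re face of C2 (this gives 2S), add 1,4 and not 1,2, and ignore the prenyl alkene and the acetals.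

**11 ⇒ 10 ⇒ 9 ⇒ 8.** The O1–C2 bond is cut (oxa-Michael closure of ring C onto an ynone), then the C3–C4 bond (acetylide addition to an aldehyde, followed by oxidation). C2 and C3 come from acetylene, and ring C closes without any stereochemical issue. The demand is that the only free hydroxyl in 10 is the future O1; this holds by construction, so the closure cannot give a constitutional isomer.

**8 ⇒ 7.** The C4–C4a bond is cut. In 7 the position ortho to the free hydroxyl is the only aromatic C–H left, so a phenoxide-directed formylation has a single site. The demand is only that formylation is faster than further reaction of the aldehyde.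

**7 ⇒ 6 ⇒ 5 ⇒ 4.** The C8–C1″ bond is cut and traced back to an O1-bound 1,1-dimethylallyl group (aromatic [3,3] shift), then the O1–C bond of the propargyl ether is cut. The prenyl group is delivered intramolecularly from the unique oxygen to an ortho carbon, and since the two ortho carbons of 4 are equivalent only one product can form. The forward steps need a clean alkyne-to-alkene reduction and a concerted [3,3] shift, not ionisation.

**4 ⇒ 3 ⇒ 2 ⇒ 1.** The C8a–O1 bond is cut (C–O from C–B from C–H), then the two O–CH2OCH3 bonds. This reaches the cheap, symmetric 1; the oxygen para to the methyl is introduced last and is therefore the only free one. The demand is borylation at the one C–H of 2 that has no ortho substituent.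

## Other disconnections considered

**Alternative 1:** the first plan that comes to mind. Cut O1–C2 and C2–C3: Claisen–Schmidt condensation of acetophenone A1 with 4-hydroxybenzaldehyde to chalcone A2, then 6-endo-trig oxa-Michael closure. In A2 both ortho hydroxyls can add, so the target would be accompanied by its 8-methyl-6-prenyl isomer A3. The closure is also reversible through the same retro-oxa-Michael pathway that racemises flavanones, so enantioselectivity imposed by a chiral catalyst is open to erosion, and high selectivity generally calls for an extra activating group at C3 that must be installed and removed. The chosen plan makes C2 in an irreversible C–C bond formation on a substrate whose constitution is already fixed.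

**Alternative 2:** cut the C2–H bond: enantioselective conjugate reduction or asymmetric hydrogenation of flavone A4. Ring B must then be attached earlier by aroylation and Baker–Venkataraman rearrangement, which adds steps. The C2=C3 bond of A4 is a trisubstituted, doubly donor-substituted enone and a poor hydride acceptor, while hydrogenation catalysts are expected to touch the prenyl alkene and over-reduce C4=O, forcing a re-oxidation. The chosen step adds a carbon nucleophile to a less substituted C2=C3 bond and needs no reductant.

**Alternative 3:** cut the C8–C1″ bond last: Lewis-acid-promoted para-Claisen–Cope relay (for example with Eu(fod)3) of a prenyl group from O5 to C8 in flavanone A5, made from A6. This uses the para relation of C8 to O5 and the blocking methyl at C6 and would fix the prenyl position well. It leaves the C2 configuration and the 6-methyl constitution of A6 unsolved, since A6 still comes from an ambiguous chalcone closure. It also exposes the labile stereocentre to Lewis acid and heat and needs extra steps to tell O5 from O7 and O4′. The chosen plan settles the prenyl position by symmetry at 4, before any stereocentre exists.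

Key step: step 8

**Remarks on the chemistry.** 12 and both enantiomers of t-BuPyOX are taken as purchasable. Atom numbers follow flavanone numbering; C1″ is the benzylic carbon of the prenyl group. The ligand enantiomer in step 8 is assigned by analogy with cyclic enones and is a prediction.

## Steps

**Step 1**
Reactants: 1 2-methylbenzene-1,3-diol (2-methylresorcinol)
Product: 2 1,3-bis(methoxymethoxy)-2-methylbenzene
Conditions: MOMCl (2.5 equiv), iPr2NEt, CH2Cl2, 0 °C to rt
Reagents that add atoms: chloromethyl methyl ether, COCCl
Why: Double O-alkylation of the phenols with a chloromethyl ether; the acetals tolerate base, organometallics, heat and mild oxidants and leave under mild acid at the end.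

**Step 2**
Reactants: 2 1,3-bis(methoxymethoxy)-2-methylbenzene
Product: 4 3,5-bis(methoxymethoxy)-4-methylphenol, via arylboronate 3 (not isolated)
Conditions: B2pin2 (1.0 equiv), [Ir(OMe)(cod)]2 (1.5 mol %), 4,4′-di-tert-butyl-2,2′-bipyridine (3 mol %), THF, 80 °C; then aq NaOH, H2O2, 0 °C to rt
Reagents that add atoms: bis(pinacolato)diboron, CC1(C)OB(OC1(C)C)B1OC(C)(C)C(C)(C)O1 (boron and pinacol atoms of 3); hydrogen peroxide, OO (phenol oxygen of 4)
Why: Sterically governed iridium-catalysed aromatic C–H borylation (Hartwig–Miyaura type) should select C5, the only C–H without an ortho substituent; oxidation of the C–B bond then gives the phenol whose oxygen is para to the methyl group, the future O1.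

**Step 3**
Reactants: 4 3,5-bis(methoxymethoxy)-4-methylphenol
Product: 5 1,3-bis(methoxymethoxy)-2-methyl-5-[(2-methylbut-3-yn-2-yl)oxy]benzene
Conditions: 3-chloro-3-methylbut-1-yne, DBU, CuCl2·2H2O (1 mol %), MeCN, 0 °C to rt
Reagents that add atoms: 3-chloro-3-methylbut-1-yne, C#CC(C)(C)Cl
Why: Copper-catalysed O-propargylation of a phenol with a tertiary propargylic chloride is the standard entry to aryl 1,1-dimethylpropargyl ethers, and the hydroxyl of 4 is unhindered.

**Step 4**
Reactants: 5 1,3-bis(methoxymethoxy)-2-methyl-5-[(2-methylbut-3-yn-2-yl)oxy]benzene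
Product: 7 3,5-bis(methoxymethoxy)-4-methyl-2-(3-methylbut-2-en-1-yl)phenol, via allyl ether 6 (not isolated)
Conditions: H2 (1 atm), Pd/CaCO3 poisoned with Pb(OAc)2 (Lindlar catalyst), quinoline, EtOAc, rt; filter; toluene, 110 °C
Reagents that add atoms: none
Why: Semi-hydrogenation gives the aryl 1,1-dimethylallyl ether, which undergoes aromatic Claisen rearrangement on heating; allyl inversion turns the tertiary ether into the linear prenyl group, and the two ortho carbons are equivalent, so one phenol should result.

**Step 5**
Reactants: 7 3,5-bis(methoxymethoxy)-4-methyl-2-(3-methylbut-2-en-1-yl)phenol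
Product: 8 2-hydroxy-4,6-bis(methoxymethoxy)-5-methyl-3-(3-methylbut-2-en-1-yl)benzaldehyde
Conditions: MgCl2, Et3N, (CH2O)n, MeCN, 80 °C; cold aq NH4Cl
Reagents that add atoms: paraformaldehyde (as formaldehyde), C=O
Why: Magnesium-phenoxide-directed ortho-formylation (Casnati–Skattebøl type) delivers formaldehyde ortho to the free hydroxyl, where the last aromatic C–H sits; a second formaldehyde accepts the hydride.

**Step 6**
Reactants: 8 2-hydroxy-4,6-bis(methoxymethoxy)-5-methyl-3-(3-methylbut-2-en-1-yl)benzaldehyde
Product: 9 rac-1-[2-hydroxy-4,6-bis(methoxymethoxy)-5-methyl-3-(3-methylbut-2-en-1-yl)phenyl]prop-2-yn-1-ol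
Conditions: HC≡CMgBr (3 equiv), THF, 0 °C to rt; aq NH4Cl
Reagents that add atoms: ethynylmagnesium bromide, C#C[Mg]Br
Why: 1,2-Addition of an alkynyl Grignard reagent to the aldehyde after the first equivalent has deprotonated the phenol; the carbinol centre is racemic and is removed in step 7.

**Step 7**
Reactants: 9 rac-1-[2-hydroxy-4,6-bis(methoxymethoxy)-5-methyl-3-(3-methylbut-2-en-1-yl)phenyl]prop-2-yn-1-ol
Product: 11 5,7-bis(methoxymethoxy)-6-methyl-8-(3-methylbut-2-en-1-yl)-4H-chromen-4-one, via ynone 10 (not isolated)
Conditions: MnO2 (activated, excess), CH2Cl2, rt; filter; K2CO3, acetone, rt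
Reagents that add atoms: none
Why: MnO2 oxidises the benzylic, propargylic alcohol selectively, and the phenoxide then closes ring C by 6-endo-dig oxa-Michael addition to the terminal ynone; the only free oxygen is the one para to the methyl group, so the chromone constitution is fixed.

**Step 8**
Reactants: 11 5,7-bis(methoxymethoxy)-6-methyl-8-(3-methylbut-2-en-1-yl)-4H-chromen-4-one; 12 [4-(methoxymethoxy)phenyl]boronic acid (2.5 equiv)
Product: 13 (2S)-5,7-bis(methoxymethoxy)-2-[4-(methoxymethoxy)phenyl]-6-methyl-8-(3-methylbut-2-en-1-yl)-2,3-dihydro-4H-chromen-4-one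
Conditions: Pd(OCOCF3)2 (5 mol %), (R)-4-tert-butyl-2-(pyridin-2-yl)-4,5-dihydrooxazole ((R)-t-BuPyOX, 6 mol %), NH4PF6 (30 mol %), H2O (5 equiv), ClCH2CH2Cl, 60 °C, air
Reagents that add atoms: none
Why: This is a Hayashi–Miyaura-type asymmetric conjugate addition run with a cationic divalent palladium/pyridine–oxazoline catalyst, a reaction type established for chromones and arylboronic acids. Transmetalation of 12 to the cationic palladium hydroxo/aqua complex gives an aryl–palladium species; the C2=C3 bond of 11 coordinates and inserts into the Pd–aryl bond (aryl to C2, palladium to C3), and water protonates the palladium enolate and regenerates the catalyst without a change of oxidation state. The step closes no ring; it forms the C2–C1′ bond and joins ring B to the ring A/ring C bicycle. C2 is the only new stereocentre and is set in the insertion by the ligand: the tert-butyl group of the oxazoline blocks one quadrant so that the aryl group reaches the Re face of C2, which gives (2S); by analogy with cyclic enones the (R)-ligand is expected to do this, and the mirror-image ligand would be used if the sense proved opposite. The selectivities needed are 1,4 over 1,2 (intrinsic to carbopalladation of an enone), enone over prenyl alkene (the unactivated trisubstituted alkene should neither bind nor insert competitively) and survival of the acetals (neutral to weakly acidic aqueous medium). The C8 prenyl and C6 methyl groups are remote from C2, and the peri 5-acetal lies on the carbonyl side, away from the reacting carbon. Because 13 has no free 5-hydroxyl and no base is present, retro-oxa-Michael opening should not erode the configuration. The excess of 12 compensates for protodeboronation of this electron-rich boronic acid.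

**Step 9**
Reactants: 13 (2S)-5,7-bis(methoxymethoxy)-2-[4-(methoxymethoxy)phenyl]-6-methyl-8-(3-methylbut-2-en-1-yl)-2,3-dihydro-4H-chromen-4-one
Product: 14 (2S)-5,7-dihydroxy-2-(4-hydroxyphenyl)-6-methyl-8-(3-methylbut-2-en-1-yl)-2,3-dihydro-4H-chromen-4-one (6-methyl-8-prenylnaringenin)
Conditions: 3 M aq HCl, MeOH, rt to 40 °C
Reagents that add atoms: none
Why: Acid-catalysed transacetalisation of the three aryl methoxymethyl ethers to methanol; the low temperature should keep prenyl/7-OH hydroalkoxylation and acid-induced opening at C2 slow, so the (2S) configuration is retained.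

## Compound list

1 | 2-methylbenzene-1,3-diol (2-methylresorcinol) | Cc1c(O)cccc1O | starting material
2 | 1,3-bis(methoxymethoxy)-2-methylbenzene | COCOc1cccc(OCOC)c1C | intermediate
3 | 2-[3,5-bis(methoxymethoxy)-4-methylphenyl]-4,4,5,5-tetramethyl-1,3,2-dioxaborolane | COCOc1cc(B2OC(C)(C)C(C)(C)O2)cc(OCOC)c1C | intermediate (not isolated)
4 | 3,5-bis(methoxymethoxy)-4-methylphenol | COCOc1cc(O)cc(OCOC)c1C | intermediate
5 | 1,3-bis(methoxymethoxy)-2-methyl-5-[(2-methylbut-3-yn-2-yl)oxy]benzene | COCOc1cc(OC(C)(C)C#C)cc(OCOC)c1C | intermediate
6 | 1,3-bis(methoxymethoxy)-2-methyl-5-[(2-methylbut-3-en-2-yl)oxy]benzene | COCOc1cc(OC(C)(C)C=C)cc(OCOC)c1C | intermediate (not isolated)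
7 | 3,5-bis(methoxymethoxy)-4-methyl-2-(3-methylbut-2-en-1-yl)phenol | COCOc1cc(O)c(CC=C(C)C)c(OCOC)c1C | intermediate
8 | 2-hydroxy-4,6-bis(methoxymethoxy)-5-methyl-3-(3-methylbut-2-en-1-yl)benzaldehyde | COCOc1c(C)c(OCOC)c(C=O)c(O)c1CC=C(C)C | intermediate
9 | rac-1-[2-hydroxy-4,6-bis(methoxymethoxy)-5-methyl-3-(3-methylbut-2-en-1-yl)phenyl]prop-2-yn-1-ol | COCOc1c(C)c(OCOC)c(C(O)C#C)c(O)c1CC=C(C)C | intermediate
10 | 1-[2-hydroxy-4,6-bis(methoxymethoxy)-5-methyl-3-(3-methylbut-2-en-1-yl)phenyl]prop-2-yn-1-one | COCOc1c(C)c(OCOC)c(C(=O)C#C)c(O)c1CC=C(C)C | intermediate (not isolated)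
11 | 5,7-bis(methoxymethoxy)-6-methyl-8-(3-methylbut-2-en-1-yl)-4H-chromen-4-one | COCOc1c(C)c(OCOC)c2c(=O)ccoc2c1CC=C(C)C | intermediate
12 | [4-(methoxymethoxy)phenyl]boronic acid | COCOc1ccc(B(O)O)cc1 | starting material
13 | (2S)-5,7-bis(methoxymethoxy)-2-[4-(methoxymethoxy)phenyl]-6-methyl-8-(3-methylbut-2-en-1-yl)-2,3-dihydro-4H-chromen-4-one | CC(C)=CCc1c(OCOC)c(C)c(OCOC)c2c1O[C@H](c1ccc(OCOC)cc1)CC2=O | intermediate
14 | (2S)-5,7-dihydroxy-2-(4-hydroxyphenyl)-6-methyl-8-(3-methylbut-2-en-1-yl)-2,3-dihydro-4H-chromen-4-one (6-methyl-8-prenylnaringenin) | CC(C)=CCc1c(O)c(C)c(O)c2c1O[C@H](c1ccc(O)cc1)CC2=O | target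

## Step count and least certain steps

Total: 9 steps. Longest linear sequence: 9 steps (1 to 14); 12 is purchased.

**Step 8 (key).** The 5,7-dioxygenated chromone is a weak acceptor, so insertion may be slow enough for protodeboronation of the electron-rich boronic acid to dominate. Facial selectivity may also fall short on this fully substituted substrate, and the peri acetal could be partly lost. Fallback, from 11 back to 13: an achiral, more active diene–rhodium catalyst ([Rh(OH)(cod)]2, monovalent rhodium, with 12 in dioxane/H2O at 50 °C) would give the racemic flavanone rac-5,7-bis(methoxymethoxy)-2-[4-(methoxymethoxy)phenyl]-6-methyl-8-(3-methylbut-2-en-1-yl)-2,3-dihydro-4H-chromen-4-one F1. Kinetic resolution by asymmetric transfer hydrogenation (RuCl(p-cymene)[(R,R)-TsDPEN], HCO2H/Et3N, EtOAc, rt, stopped near half conversion) is then expected to reduce the (2R)-antipode to the cis-alcohol (2R,4R)-5,7-bis(methoxymethoxy)-2-[4-(methoxymethoxy)phenyl]-6-methyl-8-(3-methylbut-2-en-1-yl)-3,4-dihydro-2H-chromen-4-ol F2 and leave the (2S)-ketone, which is 13. The stereocentre then comes from a resolution and not from the C–C bond formation, at the cost of at most half the material.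

**Step 4.** Over-reduction of the alkyne would give an ether that cannot rearrange, and ionisation of the tertiary allylic aryl ether (loss of the side chain) may compete with the [3,3] shift on heating. Fallback, from 4 back to 7: mono-iodination (N-iodosuccinimide, 1.0 equiv, CH2Cl2, −20 °C) would give 2-iodo-3,5-bis(methoxymethoxy)-4-methylphenol F3. Stille coupling with tributyl(3-methylbut-2-en-1-yl)stannane (Pd(PPh3)4, DMF, 80 °C) would then attach the prenyl group by cross-coupling instead of by sigmatropic shift and give 7.

**Step 7.** The terminal ynone is a very reactive acceptor, so intermolecular conjugate addition and oligomerisation, or closure through the α-carbon, may compete with the 6-endo closure. Fallback, from 8 back to 11, avoiding any ynone: MeMgBr (excess, THF, 0 °C) would give rac-1-[2-hydroxy-4,6-bis(methoxymethoxy)-5-methyl-3-(3-methylbut-2-en-1-yl)phenyl]ethan-1-ol F4. MnO2 (CH2Cl2, rt) would give 1-[2-hydroxy-4,6-bis(methoxymethoxy)-5-methyl-3-(3-methylbut-2-en-1-yl)phenyl]ethan-1-one F5. N,N-Dimethylformamide dimethyl acetal (toluene, 90 °C) would give the enaminone (E)-3-(dimethylamino)-1-[2-hydroxy-4,6-bis(methoxymethoxy)-5-methyl-3-(3-methylbut-2-en-1-yl)phenyl]prop-2-en-1-one F6, which closes to 11 by addition–elimination with loss of dimethylamine (catalytic AcOH, EtOH, 60 °C).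

**Step 9.** Acid-catalysed hydroalkoxylation of the prenyl alkene by the adjacent 7-OH (closure to a dimethylchroman), and acid-induced opening at C2 with loss of enantiopurity, may set in if the 7- and 4′-acetals need forcing. Fallback, from 13 back to 14, replacing protic hydrolysis by an acetal-to-silyl-ether exchange: TMSOTf with 2,2′-bipyridyl (CH2Cl2, 0 °C) would convert the three aryl acetals into (2S)-6-methyl-8-(3-methylbut-2-en-1-yl)-5,7-bis[(trimethylsilyl)oxy]-2-{4-[(trimethylsilyl)oxy]phenyl}-2,3-dihydro-4H-chromen-4-one F7. Addition of water at rt would hydrolyse it to 14 under near-neutral conditions.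

## Further compounds

F1 | step 8 | rac-5,7-bis(methoxymethoxy)-2-[4-(methoxymethoxy)phenyl]-6-methyl-8-(3-methylbut-2-en-1-yl)-2,3-dihydro-4H-chromen-4-one | CC(C)=CCc1c(OCOC)c(C)c(OCOC)c2c1OC(c1ccc(OCOC)cc1)CC2=O
F2 | step 8 | (2R,4R)-5,7-bis(methoxymethoxy)-2-[4-(methoxymethoxy)phenyl]-6-methyl-8-(3-methylbut-2-en-1-yl)-3,4-dihydro-2H-chromen-4-ol | CC(C)=CCc1c(OCOC)c(C)c(OCOC)c2c1O[C@@H](c1ccc(OCOC)cc1)C[C@H]2O
F3 | step 4 | 2-iodo-3,5-bis(methoxymethoxy)-4-methylphenol | COCOc1cc(O)c(I)c(OCOC)c1C
F4 | step 7 | rac-1-[2-hydroxy-4,6-bis(methoxymethoxy)-5-methyl-3-(3-methylbut-2-en-1-yl)phenyl]ethan-1-ol | COCOc1c(C)c(OCOC)c(C(C)O)c(O)c1CC=C(C)C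
F5 | step 7 | 1-[2-hydroxy-4,6-bis(methoxymethoxy)-5-methyl-3-(3-methylbut-2-en-1-yl)phenyl]ethan-1-one | COCOc1c(C)c(OCOC)c(C(C)=O)c(O)c1CC=C(C)C
F6 | step 7 | (E)-3-(dimethylamino)-1-[2-hydroxy-4,6-bis(methoxymethoxy)-5-methyl-3-(3-methylbut-2-en-1-yl)phenyl]prop-2-en-1-one | COCOc1c(C)c(OCOC)c(C(=O)/C=C/N(C)C)c(O)c1CC=C(C)C
F7 | step 9 | (2S)-6-methyl-8-(3-methylbut-2-en-1-yl)-5,7-bis[(trimethylsilyl)oxy]-2-{4-[(trimethylsilyl)oxy]phenyl}-2,3-dihydro-4H-chromen-4-one | CC(C)=CCc1c(O[Si](C)(C)C)c(C)c(O[Si](C)(C)C)c2c1O[C@H](c1ccc(O[Si](C)(C)C)cc1)CC2=O
A1 | alternative 1 | 1-[2,4,6-trihydroxy-3-methyl-5-(3-methylbut-2-en-1-yl)phenyl]ethan-1-one | CC(=O)c1c(O)c(C)c(O)c(CC=C(C)C)c1O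
A2 | alternative 1 | (E)-3-(4-hydroxyphenyl)-1-[2,4,6-trihydroxy-3-methyl-5-(3-methylbut-2-en-1-yl)phenyl]prop-2-en-1-one | CC(C)=CCc1c(O)c(C)c(O)c(C(=O)/C=C/c2ccc(O)cc2)c1O
A3 | alternative 1 | 5,7-dihydroxy-2-(4-hydroxyphenyl)-8-methyl-6-(3-methylbut-2-en-1-yl)-2,3-dihydro-4H-chromen-4-one (configuration at C2 not controlled) | Cc1c(O)c(CC=C(C)C)c(O)c2c1OC(c1ccc(O)cc1)CC2=O
A4 | alternative 2 | 5,7-bis(methoxymethoxy)-2-[4-(methoxymethoxy)phenyl]-6-methyl-8-(3-methylbut-2-en-1-yl)-4H-chromen-4-one | CC(C)=CCc1c(OCOC)c(C)c(OCOC)c2c(=O)cc(-c3ccc(OCOC)cc3)oc12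
A5 | alternative 3 | 4-[(2S)-7-acetoxy-6-methyl-5-[(3-methylbut-2-en-1-yl)oxy]-4-oxo-3,4-dihydro-2H-chromen-2-yl]phenyl acetate | CC(=O)Oc1ccc([C@@H]2CC(=O)c3c(OCC=C(C)C)c(C)c(OC(C)=O)cc3O2)cc1
A6 | alternative 3 | (2S)-5,7-dihydroxy-2-(4-hydroxyphenyl)-6-methyl-2,3-dihydro-4H-chromen-4-one | Cc1c(O)cc2c(c1O)C(=O)C[C@@H](c1ccc(O)cc1)O2
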